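## Retrosynthetic overview
1. The cyclohexenone is made by Dauben–Michno 1,3-oxidative transposition of a tertiary allylic alcohol. This places the C3 methyl and the C1 carbonyl, and it is the last step.
2. The preformed butenolide is attached to a primary homoallylic iodide by a proposed new Ni cross-electrophile coupling with 4-bromofuran-2(5H)-one.
3. Both E-trisubstituted alkenes come from Zr-catalysed carboalumination (ZACA) of terminal alkynes. The alkynes are added by Negishi coupling of a 4-TMS-butynylzinc and by alkylation. The terminal CH2CH2OH comes from an alkenyllithium plus ethylene oxide.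
4. The vicinal quaternary/tertiary centres come from sequential α′-alkylation of (R)-5-methylcyclohex-2-enone, chain first and Me last, so that the new Me lands trans to the 5-Me. The enone is made from (R)-3-methylcyclohexanone.
5. Ring order: the cyclohexane ring and the butenolide ring are both preformed, so no ring is closed in the route. The cyclohexenone C=C forms in the last step.

**Assumptions**
- (R)-3-Methylcyclohexanone is commercial (from (R)-pulegone).
- The tertiary carbinol created in Step 6 is an epimer mixture; it is destroyed in Step 18, so its configuration is left unspecified.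
- The minor regioisomeric enone from Steps 1–2 (3-methylcyclohex-2-enone, achiral) is removed by chromatography.

## Route

**Step 1**
Reactants: 1 (R)-3-methylcyclohexanone
Product: 2 (R)-trimethyl{[5-methylcyclohex-1-en-1-yl]oxy}silane (kinetic TMS enol ether, C1=C6)
Conditions: LDA, THF, −78 °C; then TMSCl, −78 °C → 0 °C
Reagents that add atoms: TMSCl, C[Si](C)(C)Cl
Why: Kinetic enolisation with LDA occurs at the less hindered α-CH2 (away from the methyl), and the stereocentre is untouched. Reaction type: kinetic silyl enol ether formation.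

**Step 2**
Reactants: 2
Product: 3 (R)-5-methylcyclohex-2-en-1-one
Conditions: Pd(OAc)2 (1 equiv), MeCN, 25 °C
Reagents that add atoms: none
Why: Saegusa–Ito oxidation places the C=C on the side remote from the methyl. This leaves the α′-CH2 next to the C5-methyl carbon free for alkylation. The 5-methyl stereocentre is not acidic, so it is not racemised.

**Step 3**
Reactants: 4 4-(trimethylsilyl)but-3-yn-1-ol
Product: 5 (4-iodobut-1-yn-1-yl)trimethylsilane
Conditions: PPh3, I2, imidazole, CH2Cl2, 0 °C
Reagents that add atoms: I2, II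
Why: Garegg–Samuelsson (Appel-type) iodination gives the homopropargylic iodide used for both the enolate alkylation and the Negishi coupling.

**Step 4**
Reactants: 3; 5
Product: 6 (5R,6S)-5-methyl-6-[4-(trimethylsilyl)but-3-yn-1-yl]cyclohex-2-en-1-one (trans)
Conditions: LDA, THF, −78 °C; then HMPA and 5, −78 → −20 °C
Reagents that add atoms: none
Why: Kinetic deprotonation gives the cross-conjugated α′-dienolate, and alkylation occurs anti to the 5-Me. This centre is re-enolised in Step 5, so only its regiochemistry matters.

**Step 5**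
Reactants: 6
Product: 7 (5R,6R)-5,6-dimethyl-6-[4-(trimethylsilyl)but-3-yn-1-yl]cyclohex-2-en-1-one
Conditions: LDA, THF, −78 °C; then MeI, HMPA, −78 → 0 °C
Reagents that add atoms: MeI, CI
Why: Enolate alkylation. A(1,2) strain with the C6 chain holds the 5-Me pseudo-axial, and MeI attacks axially on the opposite face. This sets the quaternary C4 (target numbering) with Me trans to the 5-Me and the chain cis to it, as in the target. The minor epimer is removed by chromatography.

**Step 6**
Reactants: 7
Product: 8 (5R,6R)-1,5,6-trimethyl-6-[4-(trimethylsilyl)but-3-yn-1-yl]cyclohex-2-en-1-ol (C1 epimers)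
Conditions: MeLi, CeCl3, THF, −78 °C
Reagents that add atoms: MeLi, C[Li]
Why: Organocerium 1,2-addition to the hindered enone carbonyl avoids conjugate addition and enolisation. The new carbinol stereocentre is irrelevant because it is destroyed in Step 18.

**Step 7**
Reactants: 8
Product: 9 triethyl{[(5R,6R)-1,5,6-trimethyl-6-(4-TMS-but-3-yn-1-yl)cyclohex-2-en-1-yl]oxy}silane
Conditions: TESOTf, 2,6-lutidine, CH2Cl2, −78 → 0 °C
Reagents that add atoms: TESOTf, CC[Si](CC)(CC)OS(=O)(=O)C(F)(F)F
Why: Silylation masks the tertiary alcohol. Me3Al, t-BuLi and the organozinc in later steps are then tolerated, and the ring is never an enone while strong nucleophiles are present.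

**Step 8**
Reactants: 9
Product: 10 triethyl{[(5R,6R)-6-(but-3-yn-1-yl)-1,5,6-trimethylcyclohex-2-en-1-yl]oxy}silane
Conditions: K2CO3, MeOH, 25 °C
Reagents that add atoms: none
Why: Protodesilylation of the alkynyl–TMS bond leaves the tertiary TES ether intact.

**Step 9**
Reactants: 10
Product: 11 triethyl{[(5R,6R)-6-[(3E)-4-iodo-3-methylbut-3-en-1-yl]-1,5,6-trimethylcyclohex-2-en-1-yl]oxy}silane
Conditions: Me3Al, cat. Cp2ZrCl2, ClCH2CH2Cl, 25 °C; then I2, THF, −30 °C
Reagents that add atoms: Me3Al, C[Al](C)C; I2, II
Why: Negishi ZACA. Syn-methylalumination puts Me on the internal alkyne carbon and Al on the terminal carbon, so iodolysis gives the E-vinyl iodide (chain trans to I).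

**Step 10**
Reactants: 11; 5 (converted in situ to IZnCH2CH2C≡CTMS)
Product: 12 triethyl{[(5R,6R)-1,5,6-trimethyl-6-[(3E)-3-methyl-8-(trimethylsilyl)oct-3-en-7-yn-1-yl]cyclohex-2-en-1-yl]oxy}silane
Conditions: Zn dust, LiCl, I2 (cat.), THF, 25 °C (forms RZnI from 5); then 11, Pd(PPh3)4 (5 mol %), 50 °C
Reagents that add atoms: none
Why: Negishi sp2–sp3 coupling proceeds with retention of alkene geometry and builds the a4–a5 bond.

**Step 11**
Reactants: 12
Product: 13 triethyl{[(5R,6R)-6-[(3E)-3-methyloct-3-en-7-yn-1-yl]-1,5,6-trimethylcyclohex-2-en-1-yl]oxy}silane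
Conditions: K2CO3, MeOH, 25 °C
Reagents that add atoms: none
Why: Protodesilylation again, to generate the alkyne for the second ZACA.

**Step 12**
Reactants: 13
Product: 14 triethyl{[(5R,6R)-6-[(3E,7E)-8-iodo-3,7-dimethylocta-3,7-dien-1-yl]-1,5,6-trimethylcyclohex-2-en-1-yl]oxy}silane
Conditions: Me3Al, cat. Cp2ZrCl2, ClCH2CH2Cl, 25 °C; then I2, THF, −30 °C
Reagents that add atoms: Me3Al, C[Al](C)C; I2, II
Why: The second ZACA creates the second E-trisubstituted alkene. Reaction type: carboalumination/iodination, selective for the terminal alkyne over the ring and chain alkenes.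

**Step 13**
Reactants: 14
Product: 15 triethyl{[(5R,6R)-6-[(3E,7E)-10-hydroxy-3,7-dimethyldeca-3,7-dien-1-yl]-1,5,6-trimethylcyclohex-2-en-1-yl]oxy}silane
Conditions: t-BuLi (2.1 equiv), Et2O, −78 °C; then ethylene oxide, BF3·OEt2, −78 °C
Reagents that add atoms: ethylene oxide, C1CO1
Why: Lithium–iodine exchange is stereoretentive, and the alkenyllithium opens the BF3-activated epoxide at the CH2 to give the a9–a10 homoallylic alcohol. The butenolide is not yet present, so it cannot be attacked.

**Step 14**
Reactants: 15
Product: 16 triethyl{[(5R,6R)-6-[(3E,7E)-10-iodo-3,7-dimethyldeca-3,7-dien-1-yl]-1,5,6-trimethylcyclohex-2-en-1-yl]oxy}silane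
Conditions: PPh3, I2, imidazole, CH2Cl2, 0 °C
Reagents that add atoms: I2, II
Why: Garegg–Samuelsson iodination of the primary alcohol; the alkenes and the TES ether are inert.

**Step 15**
Reactants: 17 tetronic acid
Product: 18 4-bromofuran-2(5H)-one
Conditions: (COBr)2, DMF (cat.), CH2Cl2, 0 → 25 °C
Reagents that add atoms: oxalyl bromide, BrC(=O)C(=O)Br
Why: The vinylogous acid (enol) OH is converted to the vinyl bromide through a Vilsmeier-type bromide.

**Step 16**
Reactants: 16; 18
Product: 19 4-{(3E,7E)-4,8-dimethyl-10-[(1R,2R)-... i.e. (5R,6R)-1,5,6-trimethyl-1-(triethylsilyloxy)cyclohex-2-en-6-yl]deca-3,7-dien-1-yl}furan-2(5H)-one (butenolide TES ether)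
Conditions: NiBr2·diglyme (10 mol %), dtbbpy (10 mol %), Zn dust (3 equiv), 18 (3 equiv), DMA/THF, 30 °C
Reagents that add atoms: none
Why: Proposed new method: Ni-catalysed cross-electrophile coupling of an unactivated primary (homoallylic) alkyl iodide with a 4-halo-2(5H)-furanone, a β-halo enoate lactone with an acidic γ-CH2 and an electrophilic lactone. Ni(0)/bipyridine oxidatively adds into the electron-poor vinyl C–Br. Ni(I) abstracts iodine from the alkyl iodide, the primary radical recombines with vinyl–Ni(II), and reductive elimination forms the C(sp3)–C(sp2) bond. Because no organometallic nucleophile or strong base is present, the lactone and the γ-protons survive. The closest known reaction is Weix-type Ni cross-electrophile coupling of alkyl halides with vinyl bromides, and Negishi or Suzuki coupling of 4-halofuranones with aryl partners. The homoallyl radical's cyclopropylcarbinyl ring closure is degenerate here because a9 and a10 are both CH2.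

**Step 17**
Reactants: 19
Product: 20 4-{(3E,7E)-4,8-dimethyl-10-[(5R,6R)-1-hydroxy-1,5,6-trimethylcyclohex-2-en-6-yl]deca-3,7-dien-1-yl}furan-2(5H)-one, i.e. (3E,7E)-chain tertiary allylic alcohol (C1 epimers)
Conditions: HF·pyridine, THF/pyridine, 0 → 25 °C
Reagents that add atoms: none
Why: Fluoride cleaves the tertiary TES ether under non-basic conditions that do not deprotonate the butenolide.

**Step 18**
Reactants: 20
Product: 21 cyclolinteinone, (4R,5R)-3,4,5-trimethyl-4-[(3E,7E)-3,7-dimethyl-10-(5-oxo-2,5-dihydrofuran-3-yl)deca-3,7-dien-1-yl]cyclohex-2-en-1-one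
Conditions: PCC, NaOAc, Celite, CH2Cl2, 25 °C
Reagents that add atoms: none
Why: Dauben–Michno oxidative transposition. The tertiary allylic chromate ester undergoes a [3,3] shift and oxidation, so the carbonyl appears at old C3 and the Me-bearing C=C forms at C1=C2, giving the 3-methylcyclohex-2-enone. No stereocentre is touched, since C4 is quaternary and C5 is not enolisable.

## Compound list
1 | (R)-3-methylcyclohexan-1-one | C[C@@H]1CCCC(=O)C1 | starting material
2 | (R)-trimethyl{[5-methylcyclohex-1-en-1-yl]oxy}silane | C[C@@H]1CCC=C(O[Si](C)(C)C)C1 | intermediate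
3 | (R)-5-methylcyclohex-2-en-1-one | C[C@@H]1CC=CC(=O)C1 | intermediate
4 | 4-(trimethylsilyl)but-3-yn-1-ol | C[Si](C)(C)C#CCCO | starting material
5 | (4-iodobut-1-yn-1-yl)trimethylsilane | C[Si](C)(C)C#CCCI | intermediate (reagent)
6 | (5R,6S)-5-methyl-6-[4-(trimethylsilyl)but-3-yn-1-yl]cyclohex-2-en-1-one | C[C@@H]1CC=CC(=O)[C@H]1CCC#C[Si](C)(C)C | intermediate
7 | (5R,6R)-5,6-dimethyl-6-[4-(trimethylsilyl)but-3-yn-1-yl]cyclohex-2-en-1-one | C[C@@H]1CC=CC(=O)[C@]1(C)CCC#C[Si](C)(C)C | intermediate
8 | (5R,6R)-1,5,6-trimethyl-6-[4-(trimethylsilyl)but-3-yn-1-yl]cyclohex-2-en-1-ol (C1 unspecified) | C[C@@H]1CC=CC(C)(O)[C@]1(C)CCC#C[Si](C)(C)C | intermediate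
9 | TES ether of 8 | C[C@@H]1CC=CC(C)(O[Si](CC)(CC)CC)[C@]1(C)CCC#C[Si](C)(C)C | intermediate
10 | 6-(but-3-yn-1-yl) TES ether | C[C@@H]1CC=CC(C)(O[Si](CC)(CC)CC)[C@]1(C)CCC#C | intermediate
11 | E-vinyl iodide (C4 chain) | C[C@@H]1CC=CC(C)(O[Si](CC)(CC)CC)[C@]1(C)CC/C(C)=C/I | intermediate
12 | TMS-enyne chain | C[C@@H]1CC=CC(C)(O[Si](CC)(CC)CC)[C@]1(C)CC/C(C)=C/CCC#C[Si](C)(C)C | intermediate
13 | terminal-alkyne chain | C[C@@H]1CC=CC(C)(O[Si](CC)(CC)CC)[C@]1(C)CC/C(C)=C/CCC#C | intermediate
14 | E,E-diene vinyl iodide | C[C@@H]1CC=CC(C)(O[Si](CC)(CC)CC)[C@]1(C)CC/C(C)=C/CC/C(C)=C/I | intermediate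
15 | homoallylic alcohol | C[C@@H]1CC=CC(C)(O[Si](CC)(CC)CC)[C@]1(C)CC/C(C)=C/CC/C(C)=C/CCO | intermediate
16 | homoallylic iodide | C[C@@H]1CC=CC(C)(O[Si](CC)(CC)CC)[C@]1(C)CC/C(C)=C/CC/C(C)=C/CCI | intermediate
17 | tetronic acid (furan-2,4(3H,5H)-dione) | O=C1CC(=O)CO1 | starting material
18 | 4-bromofuran-2(5H)-one | O=C1C=C(Br)CO1 | intermediate (reagent)
19 | butenolide TES ether | C[C@@H]1CC=CC(C)(O[Si](CC)(CC)CC)[C@]1(C)CC/C(C)=C/CC/C(C)=C/CCC1=CC(=O)OC1 | intermediate
20 | butenolide tertiary allylic alcohol (C1 unspecified) | C[C@@H]1CC=CC(C)(O)[C@]1(C)CC/C(C)=C/CC/C(C)=C/CCC1=CC(=O)OC1 | intermediate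
21 | cyclolinteinone | CC1=CC(=O)C[C@@H](C)[C@@]1(C)CC/C(C)=C/CC/C(C)=C/CCC1=CC(=O)OC1 | target

## Totals
Total steps: 18, including two reagent-preparation steps (Steps 3 and 15). Longest linear sequence: 16 steps, from 1 to 21 (Steps 1, 2, 4–14, 16–18).

## Three steps most likely to fail
1. **Step 16 (proposed new Ni cross-electrophile coupling).** Risks are reduction or homocoupling of 18 and alkyl iodide reduction.
   Fallback, changing the bond-forming logic: convert 16 to the alkyl Grignard (Mg, THF) and add it to N-methoxy-N-methyl-2-(TBSO)acetamide to give the α-silyloxy ketone. Run a Horner–Wadsworth–Emmons reaction with (EtO)2P(O)CH2CO2Et and NaH, then remove TBS and TES with HF·pyridine and close the lactone with cat. TsOH (E isomer photo-isomerised with PhSSPh, hv). This gives 20 by known chemistry.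
2. **Step 5 (second α′-alkylation: quaternary centre, dr and yield).**
   Fallback, changing the approach: Johnson–Claisen rearrangement of (R)-3-methylcyclohexanone-derived 2,3,4-trimethylcyclohex-2-en-1-ol, using the carbinol diastereomer that puts the new CH2CO2Et chain cis to the 4-Me. Chirality transfer is suprafacial. Then homologate with LiAlH4, PPh3/I2 and LiC≡CTMS to the alkyne. Carry out allylic oxidation to the enone, Luche reduction and TES protection, re-enter at the alkyne stage (Step 8), and finish with HF·pyridine then Dess–Martin oxidation.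
3. **Step 18 (late-stage Dauben–Michno oxidation on a polyene and butenolide).** Risks are a sluggish, hindered tertiary chromate ester and acid-sensitivity of the E-alkenes.
   Fallback, changing the approach: Ph3SiOReO3- or Re2O7-catalysed 1,3-transposition of 20 to the secondary allylic alcohol (more substituted alkene), followed by Dess–Martin oxidation to 21.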